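**Retr​osynthetic overview**

1. Target 23 ⇐ global desilylation of the tris-silyl ether 22.
2. 22 ⇐ C2–C1' bond and both stereocentres in one step: enantioselective rhodium/chiral-diene conjugate arylation of 3-silyloxychromone 14 with arylboronic acid 21.
3. 14 ⇐ Stille prenylation of bromochromone 11; 11 ⇐ resorcinol (1) by Nencki acylation, bromination, enaminone ring closure with 6, and dioxirane oxidation at C3.
4. 21 ⇐ 4-bromophenol (15) by ortho-iodination, silylation, iodide-selective Stille prenylation and Br–Li exchange/borylation; prenylstannane 13 for both Stille couplings ⇐ prenyl chloride 12.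
5. Ring order: ring A (from resorcinol) → ring C (chromone closure) → ring B attached last in the key coupling.

Assumption: (S,S)-Ph-bod* [(1S,4S)-2,5-diphenylbicyclo[2.2.2]octa-2,5-diene] is taken to deliver the aryl group to the Re face of C2 of chromone 14, by analogy with its reported sense on cyclohex-2-enone; if a test run shows the opposite sense, the (R,R) ligand is used in step 13.

**Route**

Step 1
Reactants: 1 resorcinol; 2 acetic acid
Product: 3 1-(2,4-dihydroxyphenyl)ethan-1-one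
Conditions: ZnCl2 (1.2 equiv), AcOH, 145 °C
Reagents that add atoms: none
Why: Nencki reaction (ZnCl2-promoted Friedel–Crafts C-acylation); resorcinol is acylated at C4, ortho to one hydroxyl and para to the other.

Step 2
Reactants: 3 1-(2,4-dihydroxyphenyl)ethan-1-one
Product: 4 1-(5-bromo-2,4-dihydroxyphenyl)ethan-1-one
Conditions: NBS (1.0 equiv), MeCN, 0 °C
Reagents that add atoms: N-bromosuccinimide O=C1CCC(=O)N1Br
Why: Electrophilic aromatic bromination goes to C5 (ortho to the 4-OH, para to the chelated 2-OH) rather than the crowded C3 between the two oxygens; the 5-bromo isomer is confirmed by two aromatic singlets in the 1H NMR spectrum.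

Step 3
Reactants: 4 1-(5-bromo-2,4-dihydroxyphenyl)ethan-1-one
Product: 5 1-{5-bromo-2-hydroxy-4-[(triisopropylsilyl)oxy]phenyl}ethan-1-one
Conditions: TIPSCl (1.1 equiv), imidazole (2.2 equiv), DMF, 0 → 23 °C
Reagents that add atoms: triisopropylsilyl chloride CC(C)[Si](Cl)(C(C)C)C(C)C
Why: Silyl ether formation; the 2-OH is hydrogen-bonded to the ketone, so only the 4-OH is silylated, and the aryl TIPS ether survives every later step until fluoride.

Step 4
Reactants: 5 1-{5-bromo-2-hydroxy-4-[(triisopropylsilyl)oxy]phenyl}ethan-1-one; 6 N,N-dimethylformamide dimethyl acetal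
Product: 8 6-bromo-7-[(triisopropylsilyl)oxy]-4H-chromen-4-one, via enaminone 7 (not isolated)
Conditions: 6 (2.5 equiv), toluene, 95 °C; concentrate; then AcOH, 80 °C
Reagents that add atoms: none
Why: Enaminone route to chromones: condensation of the methyl ketone with the amide acetal, then acid-promoted intramolecular oxa-Michael addition and loss of dimethylamine closes ring C.

Step 5
Reactants: 8 6-bromo-7-[(triisopropylsilyl)oxy]-4H-chromen-4-one
Product: 10 6-bromo-3-hydroxy-7-[(triisopropylsilyl)oxy]-4H-chromen-4-one, via chromone epoxide 9 (not isolated)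
Conditions: DMDO (about 0.08 M in acetone, 3 equiv), CH2Cl2, 0 → 23 °C; concentrate; then TsOH·H2O (10 mol%), CH2Cl2, 23 °C
Reagents that add atoms: dimethyldioxirane CC1(C)OO1
Why: Dioxirane epoxidation of the C2=C3 bond, then acid-catalysed epoxide opening at the acetal carbon C2 and loss of H-3, gives the 3-hydroxychromone; it is run before any prenyl group is present, so the oxidant meets no other alkene.

Step 6
Reactants: 10 6-bromo-3-hydroxy-7-[(triisopropylsilyl)oxy]-4H-chromen-4-one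
Product: 11 6-bromo-3-[(tert-butyldimethylsilyl)oxy]-7-[(triisopropylsilyl)oxy]-4H-chromen-4-one
Conditions: TBSCl (1.3 equiv), imidazole (2.5 equiv), DMF, 23 °C
Reagents that add atoms: tert-butyldimethylsilyl chloride CC(C)(C)[Si](C)(C)Cl
Why: Silyl ether formation at the acidic enolic 3-OH; the TBS enol ether masks the metal-chelating 3-hydroxy-4-pyranone unit and comes off with fluoride at the end.

Step 7
Reactants: 12 1-chloro-3-methylbut-2-ene (prenyl chloride)
Product: 13 tributyl(3-methylbut-2-en-1-yl)stannane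
Conditions: Bu3SnH, LiN(iPr)2, THF, 0 °C (gives Bu3SnLi); then 12, −78 → 0 °C
Reagents that add atoms: tributyltin hydride CCCC[SnH](CCCC)CCCC
Why: SN2 substitution of the primary allylic chloride by the stannyl anion gives the linear prenylstannane.

Step 8
Reactants: 11 6-bromo-3-[(tert-butyldimethylsilyl)oxy]-7-[(triisopropylsilyl)oxy]-4H-chromen-4-one; 13 tributyl(3-methylbut-2-en-1-yl)stannane
Product: 14 3-[(tert-butyldimethylsilyl)oxy]-6-(3-methylbut-2-en-1-yl)-7-[(triisopropylsilyl)oxy]-4H-chromen-4-one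
Conditions: 13 (1.4 equiv), Pd(PPh3)4 (10 mol%), DMF, 100 °C
Reagents that add atoms: none
Why: Migita–Kosugi–Stille coupling; zerovalent palladium inserts into the aryl bromide and, after transmetalation, reductive elimination at the less substituted allyl terminus gives the linear prenyl arene under neutral conditions that leave both silyl ethers intact.

Step 9
Reactants: 15 4-bromophenol
Product: 16 4-bromo-2-iodophenol
Conditions: NIS (1.0 equiv), TsOH·H2O (10 mol%), MeCN, 23 °C
Reagents that add atoms: N-iodosuccinimide O=C1CCC(=O)N1I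
Why: Electrophilic aromatic iodination; the para position is blocked by bromine, so iodine enters ortho to the hydroxyl.

Step 10
Reactants: 16 4-bromo-2-iodophenol
Product: 17 (4-bromo-2-iodophenoxy)triisopropylsilane
Conditions: TIPSCl (1.2 equiv), imidazole (2.5 equiv), DMF, 40 °C
Reagents that add atoms: triisopropylsilyl chloride CC(C)[Si](Cl)(C(C)C)C(C)C
Why: Silyl ether formation; the TIPS ether tolerates the organolithium step and keeps the phenol from cyclising onto the ortho prenyl group later.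

Step 11
Reactants: 17 (4-bromo-2-iodophenoxy)triisopropylsilane; 13 tributyl(3-methylbut-2-en-1-yl)stannane
Product: 18 [4-bromo-2-(3-methylbut-2-en-1-yl)phenoxy]triisopropylsilane
Conditions: 13 (1.1 equiv), Pd(PPh3)4 (5 mol%), DMF, 80 °C
Reagents that add atoms: none
Why: Migita–Kosugi–Stille coupling, selective for the iodide because oxidative addition to the carbon–iodine bond is much faster than to the carbon–bromine bond, which is kept for the next step.

Step 12
Reactants: 18 [4-bromo-2-(3-methylbut-2-en-1-yl)phenoxy]triisopropylsilane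
Product: 21 {3-(3-methylbut-2-en-1-yl)-4-[(triisopropylsilyl)oxy]phenyl}boronic acid, via aryllithium 19 (not isolated), via lithium triisopropoxyborate 20 (not isolated)
Conditions: n-BuLi (1.05 equiv), THF, −78 °C; B(OiPr)3 (1.5 equiv), −78 → 0 °C; then 1 M HCl
Reagents that add atoms: triisopropyl borate CC(C)OB(OC(C)C)OC(C)C; water O
Why: Bromine–lithium exchange followed by borate trapping and acidic hydrolysis (standard arylboronic acid synthesis); the exchange at −78 °C is faster than any allylic deprotonation.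

Step 13
Reactants: 14 3-[(tert-butyldimethylsilyl)oxy]-6-(3-methylbut-2-en-1-yl)-7-[(triisopropylsilyl)oxy]-4H-chromen-4-one; 21 {3-(3-methylbut-2-en-1-yl)-4-[(triisopropylsilyl)oxy]phenyl}boronic acid
Product: 22 (2R,3R)-3-[(tert-butyldimethylsilyl)oxy]-6-(3-methylbut-2-en-1-yl)-2-{3-(3-methylbut-2-en-1-yl)-4-[(triisopropylsilyl)oxy]phenyl}-7-[(triisopropylsilyl)oxy]chroman-4-one
Conditions: [RhCl(C2H4)2]2 (2.5 mol%), (S,S)-Ph-bod* (5.5 mol%), KOH (10 mol%), 21 (2.0 equiv), 1,4-dioxane/H2O (10:1), 40 °C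
Reagents that add atoms: none
Why: Proposed new method: the monovalent rhodium/chiral diene conjugate arylation (Hayashi–Miyaura reaction), known for 3-unsubstituted chromones (the closest known reaction type) but not for 3-silyloxychromones, is extended to 14; the Ar–Rh species formed by transmetalation from 21 inserts the C2=C3 bond with the aryl group going to the Re face of C2 under ligand control (sets 2R) and rhodium to C3 on the same face, so that hydrolysis of the rhodium enolate leaves the 3-OTBS group trans to the aryl group (3R), which is also the thermodynamically preferred diequatorial arrangement reached by enolisation under the mildly basic conditions, and the two prenyl alkenes are inert to the catalyst.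

Step 14
Reactants: 22 (2R,3R)-3-[(tert-butyldimethylsilyl)oxy]-6-(3-methylbut-2-en-1-yl)-2-{3-(3-methylbut-2-en-1-yl)-4-[(triisopropylsilyl)oxy]phenyl}-7-[(triisopropylsilyl)oxy]chroman-4-one
Product: 23 Lespeflorin B1
Conditions: TBAF (6 equiv), AcOH (6 equiv), THF, 0 → 23 °C
Reagents that add atoms: none
Why: Fluoride-mediated global desilylation; the acetic acid buffer keeps the freed phenols protonated, which prevents retro-oxa-Michael ring opening and epimerisation, so neither stereocentre is touched.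

**Compound list**

1 | resorcinol | Oc1cccc(O)c1 | starting material
2 | acetic acid | CC(=O)O | starting material
3 | 1-(2,4-dihydroxyphenyl)ethan-1-one | CC(=O)c1ccc(O)cc1O | intermediate
4 | 1-(5-bromo-2,4-dihydroxyphenyl)ethan-1-one | CC(=O)c1cc(Br)c(O)cc1O | intermediate
5 | 1-{5-bromo-2-hydroxy-4-[(triisopropylsilyl)oxy]phenyl}ethan-1-one | CC(=O)c1cc(Br)c(O[Si](C(C)C)(C(C)C)C(C)C)cc1O | intermediate
6 | N,N-dimethylformamide dimethyl acetal | COC(OC)N(C)C | starting material
7 | (E)-1-{5-bromo-2-hydroxy-4-[(triisopropylsilyl)oxy]phenyl}-3-(dimethylamino)prop-2-en-1-one (enaminone) | CN(C)/C=C/C(=O)c1cc(Br)c(O[Si](C(C)C)(C(C)C)C(C)C)cc1O | intermediate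
8 | 6-bromo-7-[(triisopropylsilyl)oxy]-4H-chromen-4-one | O=c1ccoc2cc(O[Si](C(C)C)(C(C)C)C(C)C)c(Br)cc12 | intermediate
9 | rac-6-bromo-2,3-epoxy-7-[(triisopropylsilyl)oxy]chroman-4-one (chromone epoxide, racemic) | O=C1C2OC2Oc2cc(O[Si](C(C)C)(C(C)C)C(C)C)c(Br)cc21 | intermediate
10 | 6-bromo-3-hydroxy-7-[(triisopropylsilyl)oxy]-4H-chromen-4-one | O=c1c(O)coc2cc(O[Si](C(C)C)(C(C)C)C(C)C)c(Br)cc12 | intermediate
11 | 6-bromo-3-[(tert-butyldimethylsilyl)oxy]-7-[(triisopropylsilyl)oxy]-4H-chromen-4-one | O=c1c(O[Si](C)(C)C(C)(C)C)coc2cc(O[Si](C(C)C)(C(C)C)C(C)C)c(Br)cc12 | intermediate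
12 | 1-chloro-3-methylbut-2-ene (prenyl chloride) | CC(C)=CCCl | starting material
13 | tributyl(3-methylbut-2-en-1-yl)stannane | CCCC[Sn](CCCC)(CCCC)CC=C(C)C | intermediate
14 | 3-[(tert-butyldimethylsilyl)oxy]-6-(3-methylbut-2-en-1-yl)-7-[(triisopropylsilyl)oxy]-4H-chromen-4-one | O=c1c(O[Si](C)(C)C(C)(C)C)coc2cc(O[Si](C(C)C)(C(C)C)C(C)C)c(CC=C(C)C)cc12 | intermediate
15 | 4-bromophenol | Oc1ccc(Br)cc1 | starting material
16 | 4-bromo-2-iodophenol | Oc1ccc(Br)cc1I | intermediate
17 | (4-bromo-2-iodophenoxy)triisopropylsilane | CC(C)[Si](Oc1ccc(Br)cc1I)(C(C)C)C(C)C | intermediate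
18 | [4-bromo-2-(3-methylbut-2-en-1-yl)phenoxy]triisopropylsilane | CC(C)=CCc1cc(Br)ccc1O[Si](C(C)C)(C(C)C)C(C)C | intermediate
19 | {3-(3-methylbut-2-en-1-yl)-4-[(triisopropylsilyl)oxy]phenyl}lithium (aryllithium) | [Li]c1ccc(O[Si](C(C)C)(C(C)C)C(C)C)c(CC=C(C)C)c1 | intermediate
20 | lithium triisopropoxy{3-(3-methylbut-2-en-1-yl)-4-[(triisopropylsilyl)oxy]phenyl}borate | [Li+].CC(C)O[B-](OC(C)C)(OC(C)C)c1ccc(O[Si](C(C)C)(C(C)C)C(C)C)c(CC=C(C)C)c1 | intermediate
21 | {3-(3-methylbut-2-en-1-yl)-4-[(triisopropylsilyl)oxy]phenyl}boronic acid | CC(C)=CCc1cc(B(O)O)ccc1O[Si](C(C)C)(C(C)C)C(C)C | intermediate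
22 | (2R,3R)-3-[(tert-butyldimethylsilyl)oxy]-6-(3-methylbut-2-en-1-yl)-2-{3-(3-methylbut-2-en-1-yl)-4-[(triisopropylsilyl)oxy]phenyl}-7-[(triisopropylsilyl)oxy]chroman-4-one | CC(C)=CCc1cc([C@H]2Oc3cc(O[Si](C(C)C)(C(C)C)C(C)C)c(CC=C(C)C)cc3C(=O)[C@@H]2O[Si](C)(C)C(C)(C)C)ccc1O[Si](C(C)C)(C(C)C)C(C)C | intermediate
23 | Lespeflorin B1, (2R,3R)-3,7-dihydroxy-2-[4-hydroxy-3-(3-methylbut-2-en-1-yl)phenyl]-6-(3-methylbut-2-en-1-yl)chroman-4-one | CC(C)=CCc1cc([C@H]2Oc3cc(O)c(CC=C(C)C)cc3C(=O)[C@@H]2O)ccc1O | target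

**Totals**

Total step count: 14.
Longest linear sequence: 9 steps (1, 2, 3, 4, 5, 6, 8, 13, 14), which is 9/14 = 0.64 of the total. Steps 7 and 9–12 are side branches.

**Three steps most likely to fail, with fallbacks**

Step 13 (the new conjugate arylation). The 3-silyloxy group makes C2 more hindered and more electron-rich than in a plain chromone, and the enol silyl ether could hydrolyse to a chelating 3-hydroxychromone. The fallback uses only known chemistry. It sets out from bromochromone 8 and comes back to the route at 23.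
- Stille coupling of 8 with 13 (Pd(PPh3)4, DMF, 95 °C) gives 6-(3-methylbut-2-en-1-yl)-7-[(triisopropylsilyl)oxy]-4H-chromen-4-one F1.
- The established rhodium/chiral-diene 1,4-addition of 21 to this 3-unsubstituted chromone ([RhCl(C2H4)2]2, (S,S)-Ph-bod*, KOH, dioxane/H2O, 40 °C) gives (2S)-6-(3-methylbut-2-en-1-yl)-2-{3-(3-methylbut-2-en-1-yl)-4-[(triisopropylsilyl)oxy]phenyl}-7-[(triisopropylsilyl)oxy]chroman-4-one F2.
- KN(SiMe3)2 in THF at −78 °C gives potassium (2S)-6-(3-methylbut-2-en-1-yl)-2-{3-(3-methylbut-2-en-1-yl)-4-[(triisopropylsilyl)oxy]phenyl}-7-[(triisopropylsilyl)oxy]-2H-chromen-4-olate F3 (not isolated).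
- Davis oxidation with trans-2-(phenylsulfonyl)-3-phenyloxaziridine hydroxylates the enolate anti to the C2 aryl group, without touching the prenyl alkenes, to give (2R,3R)-3-hydroxy-6-(3-methylbut-2-en-1-yl)-2-{3-(3-methylbut-2-en-1-yl)-4-[(triisopropylsilyl)oxy]phenyl}-7-[(triisopropylsilyl)oxy]chroman-4-one F4.
- TBAF/AcOH in THF removes the two TIPS groups and gives 23.

Step 8 (Stille prenylation of the hindered bromide ortho to the OTIPS group; slow oxidative addition and possible alpha/gamma mixtures). The fallback replaces direct prenyl transfer by allylation and cross-metathesis. It sets out from 11 and comes back at 14.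
- Stille coupling of 11 with allyltributylstannane (Pd(PPh3)4, DMF, 95 °C), which transmetalates faster and has no regiochemical ambiguity, gives 6-allyl-3-[(tert-butyldimethylsilyl)oxy]-7-[(triisopropylsilyl)oxy]-4H-chromen-4-one F5.
- Olefin cross-metathesis with excess 2-methylbut-2-ene (second-generation Grubbs catalyst RuCl2(=CHPh)(PCy3)(H2IMes), CH2Cl2, 40 °C) gives 14.

Step 5 (epoxidation of an electron-poor chromone and rearrangement of a labile epoxide). The fallback oxygenates the ketone alpha-carbon before ring C is closed, so no chromone epoxide is needed. It sets out from 5 and comes back at 11.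
- TMSOTf/Et3N (CH2Cl2, 0 °C) gives 1-{5-bromo-4-[(triisopropylsilyl)oxy]-2-[(trimethylsilyl)oxy]phenyl}-1-[(trimethylsilyl)oxy]ethene F6.
- Rubottom oxidation (mCPBA, NaHCO3, CH2Cl2, 0 °C) gives 1-{5-bromo-4-[(triisopropylsilyl)oxy]-2-[(trimethylsilyl)oxy]phenyl}-2-[(trimethylsilyl)oxy]ethan-1-one F7 (not isolated).
- Citric acid/MeOH work-up gives 1-{5-bromo-2-hydroxy-4-[(triisopropylsilyl)oxy]phenyl}-2-hydroxyethan-1-one F8.
- TBSCl/imidazole (CH2Cl2, 0 °C) silylates the primary alcohol to 2-[(tert-butyldimethylsilyl)oxy]-1-{5-bromo-2-hydroxy-4-[(triisopropylsilyl)oxy]phenyl}ethan-1-one F9.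
- Condensation with 6 (toluene, 95 °C) gives 1-{5-bromo-2-hydroxy-4-[(triisopropylsilyl)oxy]phenyl}-2-[(tert-butyldimethylsilyl)oxy]-3-(dimethylamino)prop-2-en-1-one F10 (not isolated), which closes in AcOH at 80 °C to 11.

**Further compounds**

F1 | step 13 | 6-(3-methylbut-2-en-1-yl)-7-[(triisopropylsilyl)oxy]-4H-chromen-4-one | O=c1ccoc2cc(O[Si](C(C)C)(C(C)C)C(C)C)c(CC=C(C)C)cc12
F2 | step 13 | (2S)-6-(3-methylbut-2-en-1-yl)-2-{3-(3-methylbut-2-en-1-yl)-4-[(triisopropylsilyl)oxy]phenyl}-7-[(triisopropylsilyl)oxy]chroman-4-one | CC(C)=CCc1cc([C@H]2Oc3cc(O[Si](C(C)C)(C(C)C)C(C)C)c(CC=C(C)C)cc3C(=O)C2)ccc1O[Si](C(C)C)(C(C)C)C(C)C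
F3 | step 13 | potassium (2S)-6-(3-methylbut-2-en-1-yl)-2-{3-(3-methylbut-2-en-1-yl)-4-[(triisopropylsilyl)oxy]phenyl}-7-[(triisopropylsilyl)oxy]-2H-chromen-4-olate | CC(C)=CCc1cc([C@H]2Oc3cc(O[Si](C(C)C)(C(C)C)C(C)C)c(CC=C(C)C)cc3C([O-])=C2)ccc1O[Si](C(C)C)(C(C)C)C(C)C.[K+]
F4 | step 13 | (2R,3R)-3-hydroxy-6-(3-methylbut-2-en-1-yl)-2-{3-(3-methylbut-2-en-1-yl)-4-[(triisopropylsilyl)oxy]phenyl}-7-[(triisopropylsilyl)oxy]chroman-4-one | CC(C)=CCc1cc([C@H]2Oc3cc(O[Si](C(C)C)(C(C)C)C(C)C)c(CC=C(C)C)cc3C(=O)[C@@H]2O)ccc1O[Si](C(C)C)(C(C)C)C(C)C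
F5 | step 8 | 6-allyl-3-[(tert-butyldimethylsilyl)oxy]-7-[(triisopropylsilyl)oxy]-4H-chromen-4-one | O=c1c(O[Si](C)(C)C(C)(C)C)coc2cc(O[Si](C(C)C)(C(C)C)C(C)C)c(CC=C)cc12
F6 | step 5 | 1-{5-bromo-4-[(triisopropylsilyl)oxy]-2-[(trimethylsilyl)oxy]phenyl}-1-[(trimethylsilyl)oxy]ethene | C=C(O[Si](C)(C)C)c1cc(Br)c(O[Si](C(C)C)(C(C)C)C(C)C)cc1O[Si](C)(C)C
F7 | step 5 | 1-{5-bromo-4-[(triisopropylsilyl)oxy]-2-[(trimethylsilyl)oxy]phenyl}-2-[(trimethylsilyl)oxy]ethan-1-one | C[Si](C)(C)OCC(=O)c1cc(Br)c(O[Si](C(C)C)(C(C)C)C(C)C)cc1O[Si](C)(C)C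
F8 | step 5 | 1-{5-bromo-2-hydroxy-4-[(triisopropylsilyl)oxy]phenyl}-2-hydroxyethan-1-one | O=C(CO)c1cc(Br)c(O[Si](C(C)C)(C(C)C)C(C)C)cc1O
F9 | step 5 | 2-[(tert-butyldimethylsilyl)oxy]-1-{5-bromo-2-hydroxy-4-[(triisopropylsilyl)oxy]phenyl}ethan-1-one | O=C(CO[Si](C)(C)C(C)(C)C)c1cc(Br)c(O[Si](C(C)C)(C(C)C)C(C)C)cc1O
F10 | step 5 | 1-{5-bromo-2-hydroxy-4-[(triisopropylsilyl)oxy]phenyl}-2-[(tert-butyldimethylsilyl)oxy]-3-(dimethylamino)prop-2-en-1-one | CN(C)C=C(O[Si](C)(C)C(C)(C)C)C(=O)c1cc(Br)c(O[Si](C(C)C)(C(C)C)C(C)C)cc1O
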